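## Retrosynthetic overview

1. Target ⇐ its bis-TIPS ether methyl ester; the last step is a one-pot desilylation and saponification.
2. Key disconnection is the benzofuran benzene ring itself (bonds C3a–C7a and C4–C5, then loss of N2 and 2 H). An intramolecular inverse-electron-demand Diels–Alder reaction of an acrylate-bearing pyridazine with a tethered vinyl group closes the carbocycle and the dihydrofuran ring together.
3. Cycloaddition substrate ⇐ SNAr of a chiral homoallylic alkoxide on methyl 3-(6-chloro-5-methoxypyridazin-3-yl)acrylate ⇐ Heck reaction of 3,6-dichloro-4-methoxypyridazine with methyl acrylate.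
4. Both stereocentres ⇐ one iridium-catalysed anti-(hydroxymethyl)allylation of O-silylated syringaldehyde with vinyl ethylene carbonate.
5. Ring order: the syringyl ring is bought; benzene ring A and the O-heterocycle are formed together in the penultimate step.

Assumption: the (S)-SEGPHOS iridium catalyst is taken to give the (1S)-carbinol in step 2 (the (R)-ligand is used if the sense is found reversed); benzofuran numbering (O1, C2, C3, C3a, C4–C7, C7a) is used for these atoms before the ring exists.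

## Route

Step 1
Reactants: 1 4-hydroxy-3,5-dimethoxybenzaldehyde (syringaldehyde)
Product: 2 3,5-dimethoxy-4-[(triisopropylsilyl)oxy]benzaldehyde
Conditions: TIPSCl, imidazole, DMF, 23 °C
Reagents that add atoms: chlorotri(propan-2-yl)silane (TIPSCl), CC(C)[Si](Cl)(C(C)C)C(C)C
Why: Imidazole-mediated O-silylation masks the only acidic OH with a bulky group that survives base, Pd and heat and is removed by fluoride at the end; no stereocentre is formed.

Step 2
Reactants: 2 3,5-dimethoxy-4-[(triisopropylsilyl)oxy]benzaldehyde; 3 4-ethenyl-1,3-dioxolan-2-one (vinyl ethylene carbonate; racemic)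
Product: 4 (1S,2R)-1-{3,5-dimethoxy-4-[(triisopropylsilyl)oxy]phenyl}-2-ethenylpropane-1,3-diol
Conditions: [Ir(cod)Cl]2 (2.5 mol %), (S)-SEGPHOS (5 mol %), 4-cyano-3-nitrobenzoic acid (10 mol %), K3PO4 (cat.), i-PrOH (2 equiv), THF, 90 °C
Reagents that add atoms: none
Why: Krische transfer-hydrogenative carbonyl (hydroxymethyl)allylation: ionisation and decarboxylation of 3 give an (E)-σ-allyl iridium alkoxide that adds to the aldehyde through a closed chair transition state, so the diol is anti, and the ligand fixes the aldehyde face, setting C1 as S and C2 as R (the later C2 and C3 of the benzofuran).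

Step 3
Reactants: 4 (1S,2R)-1-{3,5-dimethoxy-4-[(triisopropylsilyl)oxy]phenyl}-2-ethenylpropane-1,3-diol
Product: 5 (1S,2R)-1-{3,5-dimethoxy-4-[(triisopropylsilyl)oxy]phenyl}-2-{[(triisopropylsilyl)oxy]methyl}but-3-en-1-ol
Conditions: TIPSCl (1.1 equiv), imidazole, CH2Cl2, 0 → 23 °C
Reagents that add atoms: chlorotri(propan-2-yl)silane (TIPSCl), CC(C)[Si](Cl)(C(C)C)C(C)C
Why: Sterically controlled silylation takes the primary OH and leaves the hindered secondary benzylic OH free; TIPS is chosen because it migrates slowly to a neighbouring alkoxide; no stereocentre is touched.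

Step 4
Reactants: 6 3,6-dichloro-4-methoxypyridazine; 7 methyl prop-2-enoate (methyl acrylate)
Product: 8 methyl (2E)-3-(6-chloro-5-methoxypyridazin-3-yl)prop-2-enoate
Conditions: Pd(OAc)2 (3 mol %), P(t-Bu)3·HBF4 (6 mol %), Cy2NMe, 1,4-dioxane, 80 °C (6 in 1.3-fold excess)
Reagents that add atoms: none
Why: Mizoroki–Heck reaction; oxidative addition is expected at the unhindered chloride remote from the methoxy group, and syn insertion followed by syn β-hydride elimination gives the E-acrylate.

Step 5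
Reactants: 5 (1S,2R)-1-{3,5-dimethoxy-4-[(triisopropylsilyl)oxy]phenyl}-2-{[(triisopropylsilyl)oxy]methyl}but-3-en-1-ol; 8 methyl (2E)-3-(6-chloro-5-methoxypyridazin-3-yl)prop-2-enoate
Product: 9 methyl (2E)-3-{6-[((1S,2R)-1-{3,5-dimethoxy-4-[(triisopropylsilyl)oxy]phenyl}-2-{[(triisopropylsilyl)oxy]methyl}but-3-en-1-yl)oxy]-5-methoxypyridazin-3-yl}prop-2-enoate
Conditions: NaH (1.05 equiv), THF, 0 °C; then 8, 0 → 23 °C
Reagents that add atoms: none
Why: SNAr (addition–elimination): the sodium alkoxide displaces the only chloride of 8, which is activated by the ring nitrogens and the para-disposed acrylate; the C–O bond at the stereocentre is not broken, so it stays S.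

Step 6
Reactants: 9 methyl (2E)-3-{6-[((1S,2R)-1-{3,5-dimethoxy-4-[(triisopropylsilyl)oxy]phenyl}-2-{[(triisopropylsilyl)oxy]methyl}but-3-en-1-yl)oxy]-5-methoxypyridazin-3-yl}prop-2-enoate
Product: 12 methyl (2E)-3-[(2S,3R)-2-{3,5-dimethoxy-4-[(triisopropylsilyl)oxy]phenyl}-7-methoxy-3-{[(triisopropylsilyl)oxy]methyl}-2,3-dihydro-1-benzofuran-5-yl]prop-2-enoate, via diazabicyclooctadiene cycloadduct 10 (not isolated), via 3a,4-dihydrobenzofuran 11 (not isolated)
Conditions: o-C6H4Cl2 (0.01 M), BHT, 180 °C, Ar; then DDQ (1.1 equiv), 23 °C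
Reagents that add atoms: none
Why: Intramolecular inverse-electron-demand Diels–Alder reaction of the acrylate-activated 1,2-diazine with the tethered vinyl group across C3/C6 of the pyridazine (a known reaction type for alkenyl- and alkynyl-oxy pyridazines) forms C3a–C7a and C4–C5 and so closes the dihydrofuran and the six-membered carbocycle at once; retro-Diels–Alder loss of N2 and DDQ dehydrogenation give the arene, the transient C3a centre disappears, and C2 (S) and C3 (R) from step 2 are not touched.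

Step 7
Reactants: 12 methyl (2E)-3-[(2S,3R)-2-{3,5-dimethoxy-4-[(triisopropylsilyl)oxy]phenyl}-7-methoxy-3-{[(triisopropylsilyl)oxy]methyl}-2,3-dihydro-1-benzofuran-5-yl]prop-2-enoate
Product: 13 (2E)-3-[(2S,3R)-2-(4-hydroxy-3,5-dimethoxyphenyl)-3-(hydroxymethyl)-7-methoxy-2,3-dihydro-1-benzofuran-5-yl]prop-2-enoic acid
Conditions: TBAF (3 equiv), THF, 0 → 23 °C; then LiOH, H2O–MeOH, 23 °C; aq. HCl to pH 3
Reagents that add atoms: lithium hydroxide, [Li+].[OH-]
Why: Fluoride cleaves both Si–O bonds and hydroxide saponifies the methyl ester (BAc2) at room temperature, conditions that leave the trans-2,3-dihydrobenzofuran stereocentres and the E-alkene unchanged.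

## Compound list

1 | 4-hydroxy-3,5-dimethoxybenzaldehyde (syringaldehyde) | COc1cc(C=O)cc(OC)c1O | starting material
2 | 3,5-dimethoxy-4-[(triisopropylsilyl)oxy]benzaldehyde | COc1cc(C=O)cc(OC)c1O[Si](C(C)C)(C(C)C)C(C)C | intermediate
3 | 4-ethenyl-1,3-dioxolan-2-one (vinyl ethylene carbonate; racemic) | C=CC1COC(=O)O1 | starting material
4 | (1S,2R)-1-{3,5-dimethoxy-4-[(triisopropylsilyl)oxy]phenyl}-2-ethenylpropane-1,3-diol | C=C[C@H](CO)[C@H](O)c1cc(OC)c(O[Si](C(C)C)(C(C)C)C(C)C)c(OC)c1 | intermediate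
5 | (1S,2R)-1-{3,5-dimethoxy-4-[(triisopropylsilyl)oxy]phenyl}-2-{[(triisopropylsilyl)oxy]methyl}but-3-en-1-ol | C=C[C@H](CO[Si](C(C)C)(C(C)C)C(C)C)[C@H](O)c1cc(OC)c(O[Si](C(C)C)(C(C)C)C(C)C)c(OC)c1 | intermediate
6 | 3,6-dichloro-4-methoxypyridazine | COc1cc(Cl)nnc1Cl | starting material
7 | methyl prop-2-enoate (methyl acrylate) | C=CC(=O)OC | starting material
8 | methyl (2E)-3-(6-chloro-5-methoxypyridazin-3-yl)prop-2-enoate | COC(=O)/C=C/c1cc(OC)c(Cl)nn1 | intermediate
9 | methyl (2E)-3-{6-[((1S,2R)-1-{3,5-dimethoxy-4-[(triisopropylsilyl)oxy]phenyl}-2-{[(triisopropylsilyl)oxy]methyl}but-3-en-1-yl)oxy]-5-methoxypyridazin-3-yl}prop-2-enoate | C=C[C@H](CO[Si](C(C)C)(C(C)C)C(C)C)[C@H](Oc1nnc(/C=C/C(=O)OC)cc1OC)c1cc(OC)c(O[Si](C(C)C)(C(C)C)C(C)C)c(OC)c1 | intermediate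
10 | bridged [4+2] adduct: 2,3-diazabicyclo[2.2.2]octa-2,5-diene with fused tetrahydrofuran; N=N bridge between C5 and C7a; C2 (S) and C3 (R) unchanged; one of the converging C3a diastereomers drawn | COC(=O)/C=C/[C@@]12C=C(OC)[C@]3(N=N1)O[C@H](c4cc(OC)c(O[Si](C(C)C)(C(C)C)C(C)C)c(OC)c4)[C@@H](CO[Si](C(C)C)(C(C)C)C(C)C)[C@@H]3C2 | intermediate
11 | methyl (2E)-3-[(2S,3R,3aS)-2-{3,5-dimethoxy-4-[(triisopropylsilyl)oxy]phenyl}-7-methoxy-3-{[(triisopropylsilyl)oxy]methyl}-2,3,3a,4-tetrahydro-1-benzofuran-5-yl]prop-2-enoate (the 3a-epimer gives the same product) | COC(=O)/C=C/C1=CC(OC)=C2O[C@H](c3cc(OC)c(O[Si](C(C)C)(C(C)C)C(C)C)c(OC)c3)[C@@H](CO[Si](C(C)C)(C(C)C)C(C)C)[C@@H]2C1 | intermediate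
12 | methyl (2E)-3-[(2S,3R)-2-{3,5-dimethoxy-4-[(triisopropylsilyl)oxy]phenyl}-7-methoxy-3-{[(triisopropylsilyl)oxy]methyl}-2,3-dihydro-1-benzofuran-5-yl]prop-2-enoate | COC(=O)/C=C/c1cc(OC)c2O[C@H](c3cc(OC)c(O[Si](C(C)C)(C(C)C)C(C)C)c(OC)c3)[C@@H](CO[Si](C(C)C)(C(C)C)C(C)C)c2c1 | intermediate
13 | (2E)-3-[(2S,3R)-2-(4-hydroxy-3,5-dimethoxyphenyl)-3-(hydroxymethyl)-7-methoxy-2,3-dihydro-1-benzofuran-5-yl]prop-2-enoic acid | COc1cc([C@H]2Oc3c(OC)cc(/C=C/C(=O)O)cc3[C@@H]2CO)cc(OC)c1O | target

## Step count and risks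

Total steps: 7. Longest linear sequence: 6 steps (1 → 2 → 4 → 5 → 9 → 12 → 13); step 4 is a one-step side branch.

Steps most likely to fail:

Step 6 (cycloaddition and aromatisation). The unactivated vinyl group may add too slowly below the temperature at which the benzylic pyridazinyl ether degrades, and the dihydroarene 11 could isomerise (hydrogen transfer into the acrylate) before it is oxidised. The fallback sets out from 9 and comes back at 12; it makes the dienophile electron-rich and lets the ring aromatise by elimination instead of oxidation. Hydroboration of the vinyl group of 9 (9-BBN, then NaBO3) gives the primary alcohol F1, and Dess–Martin oxidation gives the aldehyde F2. Warming F2 with pyrrolidine (20 mol %, 4 Å sieves, toluene, 80–110 °C) forms the pyrrolidine enamine F3, which adds as a matched dienophile across C3/C6 of the pyridazine to the amino cycloadduct F4. Loss of N2 gives the 4-pyrrolidinyl-3a,4-dihydrobenzofuran F5, which loses pyrrolidine to deliver 12 without any oxidant.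

Step 4 (site of the Heck reaction on 6). Oxidative addition could take the chloride next to the methoxy group or give a mixture; that chloride would then also be the one an alkoxide displaces first, so the order of the two bond formations is reversed. The fallback sets out from 5 and 6 and comes back at 9. The sodium alkoxide of 5 (NaH, THF, 0 °C) is added to 6 to give the chloropyridazinyl ether F6 (ether oxygen next to OMe), and the remaining unhindered chloride of F6 is then used in the Heck reaction with 7 to give 9.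

Step 5 (SNAr of a hindered secondary alkoxide beside a methyl ester and an acrylate). If transesterification or conjugate addition competes, the C–O bond is made by palladium-catalysed etherification under weak base instead of addition–elimination, so no free alkoxide is present. The fallback sets out from 5 and 8 and comes back at 9: the two are coupled directly (Pd/RockPhos, Cs2CO3, toluene, 80 °C), and no new compound is made.

## Further compounds

F1 | step 6 | primary alcohol (anti-Markovnikov hydration product of 9; methyl (2E)-3-{6-[((1S,2R)-1-aryl-4-hydroxy-2-{[(triisopropylsilyl)oxy]methyl}butyl)oxy]-5-methoxypyridazin-3-yl}prop-2-enoate) | OCC[C@H](CO[Si](C(C)C)(C(C)C)C(C)C)[C@H](Oc1nnc(/C=C/C(=O)OC)cc1OC)c1cc(OC)c(O[Si](C(C)C)(C(C)C)C(C)C)c(OC)c1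
F2 | step 6 | aldehyde (4-oxobutyl analogue of F1) | O=CC[C@H](CO[Si](C(C)C)(C(C)C)C(C)C)[C@H](Oc1nnc(/C=C/C(=O)OC)cc1OC)c1cc(OC)c(O[Si](C(C)C)(C(C)C)C(C)C)c(OC)c1
F3 | step 6 | pyrrolidine enamine ((E)-enamine of F2) | C1CCN(C1)/C=C/[C@H](CO[Si](C(C)C)(C(C)C)C(C)C)[C@H](Oc2nnc(/C=C/C(=O)OC)cc2OC)c2cc(OC)c(O[Si](C(C)C)(C(C)C)C(C)C)c(OC)c2
F4 | step 6 | amino cycloadduct (analogue of 10 with pyrrolidin-1-yl at C4, trans to C3 across C3a–C4) | COC(=O)/C=C/[C@@]12C=C(OC)[C@]3(N=N1)O[C@H](c4cc(OC)c(O[Si](C(C)C)(C(C)C)C(C)C)c(OC)c4)[C@@H](CO[Si](C(C)C)(C(C)C)C(C)C)[C@@H]3[C@H]2N5CCCC5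
F5 | step 6 | 4-pyrrolidinyl-3a,4-dihydrobenzofuran (analogue of 11 with pyrrolidin-1-yl at C4) | COC(=O)/C=C/C1=CC(OC)=C2O[C@H](c3cc(OC)c(O[Si](C(C)C)(C(C)C)C(C)C)c(OC)c3)[C@@H](CO[Si](C(C)C)(C(C)C)C(C)C)[C@@H]2[C@H]1N4CCCC4
F6 | step 4 | chloropyridazinyl ether (6-chloro-3-[((1S,2R)-1-{3,5-dimethoxy-4-[(triisopropylsilyl)oxy]phenyl}-2-{[(triisopropylsilyl)oxy]methyl}but-3-en-1-yl)oxy]-4-methoxypyridazine) | C=C[C@H](CO[Si](C(C)C)(C(C)C)C(C)C)[C@H](Oc1nnc(Cl)cc1OC)c1cc(OC)c(O[Si](C(C)C)(C(C)C)C(C)C)c(OC)c1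
F0 | step 5 | none | none
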